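The route rests on building ring A (the cyclohexadienone whose quaternary C-4 carries methyl and geranyl) de novo by a formal [4+2] acylation–Claisen annulation. The lithium enolate of an enantiopure ethyl 2-geranyl-2-methylacetoacetate (C-3 to C-6 of ring A, stereocentre included) is C-acetoacetylated by diketene, which supplies C-1, C-2 and the acetyl group; the triketo ester so formed closes onto its own ester. One operation thus forms the C-1–C-6 and C-2–C-3 bonds, exploiting the 1,3,5-oxygenation of ring A and the quaternary carbon that blocks competing aldol modes. Ring A is then joined through a methylene bridge to a butanoylphloroglucinol–chromene dimer made by Mannich-base (o-quinone methide) couplings.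

Key step: step 3

Assumption: in step 2 the chelated lithio-enamine of the L-valine auxiliary is taken to be alkylated on the face away from the isopropyl group in the weakly coordinating toluene–THF medium, which corresponds to (R)-5; should the assay of 5 show the opposite sense, D-valine tert-butyl ester would replace 2 and nothing else would change.

Remark: 2 is used as the free base, released from its commercial hydrochloride by a bicarbonate wash.

Step 1
Reactants: 1 ethyl 2-methyl-3-oxobutanoate; 2 tert-butyl (2S)-2-amino-3-methylbutanoate (L-valine tert-butyl ester)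
Product: 3 ethyl (2Z)-3-{[(2S)-1-tert-butoxy-3-methyl-1-oxobutan-2-yl]amino}-2-methylbut-2-enoate
Conditions: BF3·OEt2 (cat.), benzene, reflux, Dean–Stark
Reagents that add atoms: none
Why: Acid-catalysed enamine condensation of a β-keto ester with a primary amine, driven by azeotropic removal of water; the N–H···O=C hydrogen bond fixes the (Z)-enamino ester.

Step 2
Reactants: 3 the enamino ester; 4 (2E)-1-bromo-3,7-dimethylocta-2,6-diene (geranyl bromide)
Product: 5 ethyl (2R,4E)-2-acetyl-2,5,9-trimethyldeca-4,8-dienoate
Conditions: LiN(i-Pr)2 (1.1 equiv), toluene–THF, −78 °C; 4, −78 → −40 °C; then aq. AcOH–NaOAc buffer, rt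
Reagents that add atoms: water, O
Why: Koga-type asymmetric alkylation of a chiral lithio-enamine (aza-enolate SN2 alkylation): lithium is held by the nitrogen, the enoate oxygen and the valine ester carbonyl, the isopropyl group shields one face, and the allylic bromide should enter at C-2 from the other face to set the quaternary centre as (R), after which mild hydrolysis of the imine frees the ketone and returns the auxiliary.

Step 3
Reactants: 5 ethyl (2R,4E)-2-acetyl-2,5,9-trimethyldeca-4,8-dienoate; 6 4-methylideneoxetan-2-one (diketene)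
Product: 8 (4R)-2-acetyl-4-[(2E)-3,7-dimethylocta-2,6-dien-1-yl]-3,5-dihydroxy-4-methylcyclohexa-2,5-dien-1-one (ring A monomer), via triketo ester 7 (not isolated)
Conditions: LiN(SiMe3)2 (1.1 equiv), THF, −78 °C; 6 (1.1 equiv), −78 → −20 °C; LiN(SiMe3)2 (1.5 equiv), −20 °C → rt; cold 1 M HCl work-up
Reagents that add atoms: none
Why: LiN(SiMe3)2 removes a proton from the acetyl methyl group of 5 (its only enolisable position), the enolate carbon attacks the lactone carbonyl of diketene, and ring opening gives the chelated lithium salt of triketo ester 7, whose diketone carbon, after a second deprotonation, attacks the ethyl ester and expels ethoxide. The closest known reaction types are the C-acetoacetylation of enolates by diketene and the Dieckmann-type Claisen closure of 3,5-dioxo esters to cyclohexane-1,3,5-triones (syncarpic acid and biomimetic acylphloroglucinol syntheses). Ring A, the only ring formed, closes by a 6-(enolexo)-exo-trig acyl substitution. No new stereocentre arises; the quaternary carbon from step 2 cannot enolise and is carried unchanged, and the annulation only fixes that the acetyl-bearing carbon lies on the former ester side, which gives the (4R) descriptor. The step needs C- over O-acylation and Claisen closure over aldol or lactone closure: the quaternary carbon removes the usual aldol partner, LiN(SiMe3)2 is too weak to form the terminal methyl carbanion needed for the other aldol mode, and the β-triketone enolate is the thermodynamic sink. The acetyl group must come in with the two-carbon unit, because the trione without it would be achiral.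

Step 4
Reactants: 9 1-(2,4,6-trihydroxyphenyl)butan-1-one
Product: 10 1-[2,6-dihydroxy-4-(methoxymethoxy)phenyl]butan-1-one
Conditions: MOMCl (1.0 equiv), i-Pr2NEt (1.1 equiv), CH2Cl2, 0 °C
Reagents that add atoms: chloromethyl methyl ether (MOMCl), COCCl
Why: Selective O-alkylation of the most acidic, non-chelated 4-hydroxyl (the 2- and 6-hydroxyls are hydrogen-bonded to and hindered by the acyl group), which blocks the para oxygen so that the pyran ring in step 5 can close only through an ortho oxygen.

Step 5
Reactants: 10 1-[2,6-dihydroxy-4-(methoxymethoxy)phenyl]butan-1-one; 11 3-methylbut-2-enal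
Product: 12 1-[7-hydroxy-5-(methoxymethoxy)-2,2-dimethyl-2H-chromen-8-yl]butan-1-one
Conditions: 11 (1.05 equiv), ethylenediammonium diacetate (10 mol %), toluene, 100 °C
Reagents that add atoms: none
Why: Amine-catalysed Knoevenagel-type condensation at C-3 of the phenol, loss of water to the o-quinone methide and oxa-6π electrocyclisation; only the free hydroxyl ortho to the acyl group flanks C-3, so the butanoyl group must end at C-8 of the chromene.

Step 6
Reactants: 12 1-[7-hydroxy-5-(methoxymethoxy)-2,2-dimethyl-2H-chromen-8-yl]butan-1-one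
Product: 13 1-(5,7-dihydroxy-2,2-dimethyl-2H-chromen-8-yl)butan-1-one
Conditions: 3 M HCl, MeOH, 40 °C
Reagents that add atoms: none
Why: Acid-catalysed acetal exchange removes the MOM group as dimethoxymethane under conditions that 2,2-dimethylchromenes are expected to tolerate.

Step 7
Reactants: 13 1-(5,7-dihydroxy-2,2-dimethyl-2H-chromen-8-yl)butan-1-one; 14 N,N-dimethylmethaniminium iodide (Eschenmoser's salt); 9 1-(2,4,6-trihydroxyphenyl)butan-1-one
Product: 16 1-{3-[(8-butanoyl-5,7-dihydroxy-2,2-dimethyl-2H-chromen-6-yl)methyl]-2,4,6-trihydroxyphenyl}butan-1-one, via Mannich base 15 (not isolated)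
Conditions: 14 (1.0 equiv), Et3N (1.0 equiv), MeCN, 0 °C → rt; then 9 (3 equiv), 70 °C
Reagents that add atoms: none
Why: Phenolic Mannich aminomethylation at C-6, the only free ring position of 13, then thermal loss of dimethylamine to the o-quinone methide and Michael-type C-benzylation of butanoylphloroglucinol, used in excess to suppress double benzylation.

Step 8
Reactants: 16 the ring B–ring C dimer; 14 N,N-dimethylmethaniminium iodide; 8 the ring A monomer
Product: 18 (4R)-2-acetyl-6-({3-butanoyl-5-[(8-butanoyl-5,7-dihydroxy-2,2-dimethyl-2H-chromen-6-yl)methyl]-2,4,6-trihydroxyphenyl}methyl)-4-[(2E)-3,7-dimethylocta-2,6-dien-1-yl]-3,5-dihydroxy-4-methylcyclohexa-2,5-dien-1-one (CNP0103039.1), via Mannich base 17 (not isolated)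
Conditions: 14 (1.0 equiv), Et3N (1.0 equiv), MeCN, 0 °C → rt; then 8 (1.1 equiv), 50 °C
Reagents that add atoms: none
Why: Mannich aminomethylation of the last free position of ring B, then o-quinone methide formation and Michael-type C-alkylation by the vinylogous acid 8 at C-6, its only unsubstituted ring carbon; the quaternary stereocentre is not touched.

Compound list

1 | ethyl 2-methyl-3-oxobutanoate | CCOC(=O)C(C)C(C)=O | starting material
2 | tert-butyl (2S)-2-amino-3-methylbutanoate (L-valine tert-butyl ester) | CC(C)[C@H](N)C(=O)OC(C)(C)C | starting material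
3 | ethyl (2Z)-3-{[(2S)-1-tert-butoxy-3-methyl-1-oxobutan-2-yl]amino}-2-methylbut-2-enoate | CCOC(=O)/C(C)=C(C)\N[C@@H](C(C)C)C(=O)OC(C)(C)C | intermediate
4 | (2E)-1-bromo-3,7-dimethylocta-2,6-diene (geranyl bromide) | BrC/C=C(\C)CCC=C(C)C | starting material
5 | ethyl (2R,4E)-2-acetyl-2,5,9-trimethyldeca-4,8-dienoate | CC(=O)[C@@](C)(C/C=C(\C)CCC=C(C)C)C(=O)OCC | intermediate
6 | 4-methylideneoxetan-2-one (diketene) | C=C1CC(=O)O1 | starting material
7 | ethyl (2R,4E)-2-(3,5-dioxohexanoyl)-2,5,9-trimethyldeca-4,8-dienoate | CC(=O)CC(=O)CC(=O)[C@@](C)(C/C=C(\C)CCC=C(C)C)C(=O)OCC | intermediate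
8 | (4R)-2-acetyl-4-[(2E)-3,7-dimethylocta-2,6-dien-1-yl]-3,5-dihydroxy-4-methylcyclohexa-2,5-dien-1-one | O=C1C=C(O)[C@@](C)(C/C=C(\C)CCC=C(C)C)C(O)=C1C(C)=O | intermediate
9 | 1-(2,4,6-trihydroxyphenyl)butan-1-one | CCCC(=O)c1c(O)cc(O)cc1O | starting material
10 | 1-[2,6-dihydroxy-4-(methoxymethoxy)phenyl]butan-1-one | CCCC(=O)c1c(O)cc(OCOC)cc1O | intermediate
11 | 3-methylbut-2-enal | CC(C)=CC=O | starting material
12 | 1-[7-hydroxy-5-(methoxymethoxy)-2,2-dimethyl-2H-chromen-8-yl]butan-1-one | CCCC(=O)c1c(O)cc(OCOC)c2C=CC(C)(C)Oc12 | intermediate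
13 | 1-(5,7-dihydroxy-2,2-dimethyl-2H-chromen-8-yl)butan-1-one | CCCC(=O)c1c(O)cc(O)c2C=CC(C)(C)Oc12 | intermediate
14 | N,N-dimethylmethaniminium iodide (Eschenmoser's salt) | C=[N+](C)C.[I-] | starting material
15 | 1-{6-[(dimethylamino)methyl]-5,7-dihydroxy-2,2-dimethyl-2H-chromen-8-yl}butan-1-one | CCCC(=O)c1c(O)c(CN(C)C)c(O)c2C=CC(C)(C)Oc12 | intermediate
16 | 1-{3-[(8-butanoyl-5,7-dihydroxy-2,2-dimethyl-2H-chromen-6-yl)methyl]-2,4,6-trihydroxyphenyl}butan-1-one | CCCC(=O)c1c(O)cc(O)c(Cc2c(O)c3c(c(C(=O)CCC)c2O)OC(C)(C)C=C3)c1O | intermediate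
17 | 1-{3-[(8-butanoyl-5,7-dihydroxy-2,2-dimethyl-2H-chromen-6-yl)methyl]-5-[(dimethylamino)methyl]-2,4,6-trihydroxyphenyl}butan-1-one | CCCC(=O)c1c(O)c(CN(C)C)c(O)c(Cc2c(O)c3c(c(C(=O)CCC)c2O)OC(C)(C)C=C3)c1O | intermediate
18 | (4R)-2-acetyl-6-({3-butanoyl-5-[(8-butanoyl-5,7-dihydroxy-2,2-dimethyl-2H-chromen-6-yl)methyl]-2,4,6-trihydroxyphenyl}methyl)-4-[(2E)-3,7-dimethylocta-2,6-dien-1-yl]-3,5-dihydroxy-4-methylcyclohexa-2,5-dien-1-one (CNP0103039.1) | CCCC(=O)c1c(O)c(CC2=C(O)[C@@](C)(C/C=C(\C)CCC=C(C)C)C(O)=C(C(C)=O)C2=O)c(O)c(Cc2c(O)c3c(c(C(=O)CCC)c2O)OC(C)(C)C=C3)c1O | target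

Total step count: 8

Longest linear sequence: 5 steps (9 → 10 → 12 → 13 → 16 → 18); the ring A branch (1 → 3 → 5 → 8) joins in step 8.

Steps most likely to fail

Step 3. Proton transfer between the enolate and diketene, or O-acylation of the enolate, may consume both partners before the C–C bond forms, and an uncyclised triketone may dehydrate to a 4-pyranone on work-up. The fallback sets out from 5 and separates the two bond formations with a masked acetoacetyl unit. The lithium enolate of 5 (LiN(i-Pr)2, 2.2 equiv, THF, −78 °C) undergoes a Claisen condensation with commercial ethyl (2-methyl-1,3-dioxolan-2-yl)acetate to give ethyl (2R,4E)-2,5,9-trimethyl-2-[4-(2-methyl-1,3-dioxolan-2-yl)-3-oxobutanoyl]deca-4,8-dienoate F1. Mild hydrolysis of the ketal (aq. AcOH, THF, 40 °C) gives 7, where the fallback rejoins the route. 7 is then cyclised to 8 in a separate operation with DBU in THF.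

Step 2. Facial discrimination in the alkylation of an acyclic lithio-enamine by an allylic bromide may be lower than needed, or opposite in sense to the assumption. The fallback sets out from 1 and 4 and replaces asymmetric synthesis by resolution. Alkylation with K2CO3 in acetone at reflux gives racemic ethyl (4E)-2-acetyl-2,5,9-trimethyldeca-4,8-dienoate F2. Preparative chromatography on a chiral stationary phase (amylose tris(3,5-dimethylphenylcarbamate), supercritical CO2–MeOH) separates 5 from its antipode, ethyl (2S,4E)-2-acetyl-2,5,9-trimethyldeca-4,8-dienoate F3, which is set aside. The route is rejoined at 5.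

Step 8. Heating may fragment and recombine the methylene bridges (retro-Michael scrambling), and the quinone methide from 17 may be intercepted by unreacted 16 instead of 8. The fallback sets out from 8 and reverses the roles of the partners. 8 is aminomethylated with 14 and Et3N in MeCN at 0 °C to give the betaine (4R)-2-acetyl-6-[(dimethylamino)methyl]-4-[(2E)-3,7-dimethylocta-2,6-dien-1-yl]-3,5-dihydroxy-4-methylcyclohexa-2,5-dien-1-one F4. F4 should lose dimethylamine at or below room temperature to the exocyclic methylene trione, which 16 traps at its single free ring position. The route is rejoined at 18 without heating.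

Further compounds

F1 | step 3 | ethyl (2R,4E)-2,5,9-trimethyl-2-[4-(2-methyl-1,3-dioxolan-2-yl)-3-oxobutanoyl]deca-4,8-dienoate | CC1(CC(=O)CC(=O)[C@@](C)(C/C=C(\C)CCC=C(C)C)C(=O)OCC)OCCO1
F2 | step 2 | ethyl (4E)-2-acetyl-2,5,9-trimethyldeca-4,8-dienoate (racemate) | CC(=O)C(C)(C/C=C(\C)CCC=C(C)C)C(=O)OCC
F3 | step 2 | ethyl (2S,4E)-2-acetyl-2,5,9-trimethyldeca-4,8-dienoate | CC(=O)[C@](C)(C/C=C(\C)CCC=C(C)C)C(=O)OCC
F4 | step 8 | (4R)-2-acetyl-6-[(dimethylamino)methyl]-4-[(2E)-3,7-dimethylocta-2,6-dien-1-yl]-3,5-dihydroxy-4-methylcyclohexa-2,5-dien-1-one | CN(C)CC1=C(O)[C@@](C)(C/C=C(\C)CCC=C(C)C)C(O)=C(C(C)=O)C1=O
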